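## Retrosynthetic overview

1. No ring is formed: both benzene rings are bought in 2,4,6-trihydroxybenzophenone 1, and all work is on the periphery of its phloroglucinol ring.
2. Key disconnection: both aryl–prenyl bonds at once, by a twofold Stille coupling of a 3,5-diiodide with a prenylstannane on the unprotected, fully substituted phenol. This replaces the usual electrophilic C-prenylation of a phloroglucinol.
3. The diiodide comes from 2-hydroxy-4,6-dimethoxybenzophenone by iodination of its only two free ring carbons, so the halogens fix where both prenyl groups go.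
4. That phenol comes from 1 by chelation-controlled bis-O-methylation, which sets the OH/OMe pattern before any acid-sensitive prenyl group is present.

Assumption: the target has no stereocentre and no stereogenic double bond (both alkenes end in CMe2), so it is achiral and there is no configuration to set.

Numbering used in all names: the ring carbon bearing the benzoyl group is C1 and the hydroxyl sits on C2.

## Route

Step 1
Reactants: 1 2,4,6-trihydroxybenzophenone
Product: 3 2-hydroxy-4,6-dimethoxybenzophenone, via 2,6-dihydroxy-4-methoxybenzophenone 2 (not isolated)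
Conditions: Me2SO4 (2.1 equiv), K2CO3 (2.2 equiv), acetone, reflux
Reagents that add atoms: dimethyl sulfate, COS(=O)(=O)OC
Why: Williamson-type O-methylation under chelation control: the non-chelated 4-OH reacts first and then one of the two equivalent ortho hydroxyls, while the last hydroxyl is held in a strong hydrogen bond to the carbonyl and is not methylated by two equivalents of Me2SO4 under these mild conditions; no stereocentre is formed.

Step 2
Reactants: 3 2-hydroxy-4,6-dimethoxybenzophenone
Product: 6 2-hydroxy-3,5-diiodo-4,6-dimethoxybenzophenone, via 2-hydroxy-3-iodo-4,6-dimethoxybenzophenone 4 (not isolated), via 2-hydroxy-5-iodo-4,6-dimethoxybenzophenone 5 (not isolated)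
Conditions: NIS (2.2 equiv), CF3CO2H (10 mol %), MeCN, 0 °C to rt, dark
Reagents that add atoms: N-iodosuccinimide, O=C1CCC(=O)N1I
Why: Electrophilic aromatic iodination (SEAr): C3 and C5 are the only unsubstituted carbons of a ring activated by three oxygen donors, whereas the benzoyl phenyl ring is deactivated, so two equivalents of electrophilic iodine can only give the 3,5-diiodide; no stereocentre is formed.

Step 3
Reactants: 6 2-hydroxy-3,5-diiodo-4,6-dimethoxybenzophenone; 7 tributyl(3-methylbut-2-en-1-yl)stannane (3.0 equiv)
Product: 10 2-hydroxy-4,6-dimethoxy-3,5-bis(3-methylbut-2-en-1-yl)benzophenone, via 2-hydroxy-5-iodo-4,6-dimethoxy-3-(3-methylbut-2-en-1-yl)benzophenone 8 (not isolated), via 2-hydroxy-3-iodo-4,6-dimethoxy-5-(3-methylbut-2-en-1-yl)benzophenone 9 (not isolated)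
Conditions: Pd(PPh3)4 (10 mol %), DMF, 90 °C, Ar
Reagents that add atoms: none
Why: Twofold Stille cross-coupling: each C–I bond adds oxidatively to zerovalent palladium, the prenyl group is transferred from tin, and reductive elimination occurs at the unhindered CH2 terminus of the allyl-type prenyl ligand, so each linear prenyl group lands where an iodine sat, under neutral conditions that spare the chelated phenol, the ketone and the trisubstituted alkenes; no stereocentre is formed.

## Compound list

1 | 2,4,6-trihydroxybenzophenone, phenyl(2,4,6-trihydroxyphenyl)methanone | O=C(c1ccccc1)c1c(O)cc(O)cc1O | starting material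
2 | 2,6-dihydroxy-4-methoxybenzophenone | COc1cc(O)c(C(=O)c2ccccc2)c(O)c1 | intermediate
3 | 2-hydroxy-4,6-dimethoxybenzophenone | COc1cc(O)c(C(=O)c2ccccc2)c(OC)c1 | intermediate
4 | 2-hydroxy-3-iodo-4,6-dimethoxybenzophenone | COc1cc(OC)c(C(=O)c2ccccc2)c(O)c1I | intermediate
5 | 2-hydroxy-5-iodo-4,6-dimethoxybenzophenone | COc1c(I)c(OC)c(C(=O)c2ccccc2)c(O)c1 | intermediate
6 | 2-hydroxy-3,5-diiodo-4,6-dimethoxybenzophenone | COc1c(I)c(O)c(C(=O)c2ccccc2)c(OC)c1I | intermediate
7 | tributyl(3-methylbut-2-en-1-yl)stannane | CCCC[Sn](CCCC)(CCCC)CC=C(C)C | starting material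
8 | 2-hydroxy-5-iodo-4,6-dimethoxy-3-(3-methylbut-2-en-1-yl)benzophenone | COc1c(I)c(OC)c(C(=O)c2ccccc2)c(O)c1CC=C(C)C | intermediate
9 | 2-hydroxy-3-iodo-4,6-dimethoxy-5-(3-methylbut-2-en-1-yl)benzophenone | COc1c(CC=C(C)C)c(OC)c(C(=O)c2ccccc2)c(O)c1I | intermediate
10 | 2-hydroxy-4,6-dimethoxy-3,5-bis(3-methylbut-2-en-1-yl)benzophenone, CNP0230472.0 (achiral) | COc1c(CC=C(C)C)c(O)c(C(=O)c2ccccc2)c(OC)c1CC=C(C)C | target

## Summary

Total step count: 3.
Longest linear sequence: 3 steps (1 → 3 → 6 → 10).

## Steps most likely to fail, with fallbacks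

**Step 3 (twofold Stille prenylation) is the riskiest.** Both coupling sites are flanked by two oxygen substituents on a very electron-rich ring. The second coupling may stall or end in protodeiodination, and part of the prenyl group may be delivered through its CMe2 end to give 1,1-dimethylallyl isomers.

The fallback sets out from 6 and comes back at 10. It builds the trisubstituted alkenes by metathesis instead of transferring them. Compound 6 is coupled twice with allyltributylstannane (Pd(PPh3)4, DMF, 90 °C), a transfer with no α/γ ambiguity. It passes through 3-allyl-2-hydroxy-5-iodo-4,6-dimethoxybenzophenone F1 and 5-allyl-2-hydroxy-3-iodo-4,6-dimethoxybenzophenone F2 (neither isolated) to give 3,5-diallyl-2-hydroxy-4,6-dimethoxybenzophenone F3. Olefin cross-metathesis of F3 with a large excess of 2-methylbut-2-ene follows (second-generation Grubbs catalyst RuCl2(H2IMes)(PCy3)(=CHPh), CH2Cl2, 40 °C). It converts the allyl groups one after the other, through 5-allyl-2-hydroxy-4,6-dimethoxy-3-(3-methylbut-2-en-1-yl)benzophenone F4 and 3-allyl-2-hydroxy-4,6-dimethoxy-5-(3-methylbut-2-en-1-yl)benzophenone F5 (neither isolated), into 10.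

**Step 1 (selective bis-O-methylation) is next.** The risk is a mixture of mono-, di- and trimethyl ethers, or some C-methylation of the phloroglucinol ring, if the chelation control is less clean than expected.

The fallback sets out from 1 and comes back at 3. It reverses the logic: methylate everything, then take one methyl off. Exhaustive methylation of 1 (excess Me2SO4, K2CO3, acetone, prolonged reflux) gives 2,4,6-trimethoxybenzophenone F6. BCl3 (1.1 equiv, CH2Cl2, −78 to 0 °C) then binds the carbonyl and cleaves one of the two equivalent ortho methoxy groups through a six-membered boron chelate. The para methoxy group is untouched, and aqueous work-up gives 3. No prenyl group is present at this stage, so the Lewis acid is harmless.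

**Step 2 (diiodination) is the least risky of the three.** The second iodination could be slow, and an electron-rich aryl iodide next to a free phenol can lose iodine again under acid or light.

The fallback sets out from 1 and comes back at 6. It changes the order of events, so the halogens go onto the far more nucleophilic triphenolate under basic conditions and the OH/OMe differentiation comes afterwards. Compound 1 is iodinated with I2 (2.1 equiv) and NaHCO3 in THF–H2O at 0 °C. It passes through 2,4,6-trihydroxy-3-iodobenzophenone F7 (not isolated) to give 2,4,6-trihydroxy-3,5-diiodobenzophenone F8. Chelation-controlled methylation of F8 (Me2SO4, 2.1 equiv, K2CO3, acetone, reflux) then proceeds through 2,6-dihydroxy-3,5-diiodo-4-methoxybenzophenone F9 (not isolated) to give 6.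

## Further compounds

F1 | step 3 | 3-allyl-2-hydroxy-5-iodo-4,6-dimethoxybenzophenone | COc1c(I)c(OC)c(C(=O)c2ccccc2)c(O)c1CC=C
F2 | step 3 | 5-allyl-2-hydroxy-3-iodo-4,6-dimethoxybenzophenone | COc1c(CC=C)c(OC)c(C(=O)c2ccccc2)c(O)c1I
F3 | step 3 | 3,5-diallyl-2-hydroxy-4,6-dimethoxybenzophenone | COc1c(CC=C)c(O)c(C(=O)c2ccccc2)c(OC)c1CC=C
F4 | step 3 | 5-allyl-2-hydroxy-4,6-dimethoxy-3-(3-methylbut-2-en-1-yl)benzophenone | COc1c(CC=C)c(OC)c(C(=O)c2ccccc2)c(O)c1CC=C(C)C
F5 | step 3 | 3-allyl-2-hydroxy-4,6-dimethoxy-5-(3-methylbut-2-en-1-yl)benzophenone | COc1c(CC=C(C)C)c(OC)c(C(=O)c2ccccc2)c(O)c1CC=C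
F6 | step 1 | 2,4,6-trimethoxybenzophenone | COc1cc(OC)c(C(=O)c2ccccc2)c(OC)c1
F7 | step 2 | 2,4,6-trihydroxy-3-iodobenzophenone | O=C(c1ccccc1)c1c(O)cc(O)c(I)c1O
F8 | step 2 | 2,4,6-trihydroxy-3,5-diiodobenzophenone | O=C(c1ccccc1)c1c(O)c(I)c(O)c(I)c1O
F9 | step 2 | 2,6-dihydroxy-3,5-diiodo-4-methoxybenzophenone | COc1c(I)c(O)c(C(=O)c2ccccc2)c(O)c1I
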